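## Structural features

The target, 2-[(3S,4R,6S)-3-hydroxy-4,6-dimethyl-6-[(2R)-2-methyl-10-phenyldecyl]-1,2-dioxan-3-yl]acetic acid, has one six-membered cyclic peroxide (O1–O2–C3–C4–C5–C6). C3 is a peroxy hemiketal carrying the acetic acid arm C2–C1, and C6 is a fully substituted peroxide carbon carrying a methyl group and the chain C7–C16 that ends in a phenyl ring. C3 and C4 are adjacent stereocentres, C6 is separated from C4 by the C5 methylene and C8 from C6 by the C7 methylene. In the chair the C3 hydroxyl is axial (anomeric) and cis to the equatorial C4 methyl, the acid arm and the C6 chain are equatorial, and the C6 methyl is axial. The fragile elements are the O–O bond (hydrogenation, phosphines, low-valent metals), the hemiketal, which is the closed form of a 4-hydroperoxy ketone and also a masked β-keto acid, and C4, which is α to that latent ketone and can epimerise through the open form. C3 needs no kinetic control, because ring–chain equilibration places its hydroxyl axial next to the equatorial C4 methyl, whereas C4 and C8 must enter as defined centres. The real difficulty is C6, a quaternary C–O centre with two alkyl groups of similar size (CH3 and CH2R) and no nearby stereocentre, together with the need to install the peroxide late and avoid reductive steps afterwards. The key step uses the fact that the ring divides into two three-atom halves: C6–O1–O2 is a methyl ketone at the peroxide level (electrophilic at C6, nucleophilic at O2), and C5–C4–C3 is a ketone homoenolate (nucleophilic at C5, electrophilic at C3) stored as the C3–C5 bond of a siloxycyclopropane.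

## Logic of the disconnections

**22 ⇒ 20 (via 21).** No skeletal bond is cut; the C1–O bonds are taken back from the acid to the primary alcohol. A free acid beside the hemiketal is a masked β-keto acid and would not survive organometallic reagents or Lewis acids, so C1 travels as a silyl ether from the first step of its fragment. The demand is a final oxidation that leaves O1–O2, the tertiary hemiketal hydroxyl and C4 alone.

**20 ⇒ 19.** The two O–Si bonds (C3–O and C1–O) are cut. 19 is what the annulation delivers, and removing the silyl ketal is also the point at which C3 comes under thermodynamic control. After this step only two diastereomers remain, differing at C6 alone, so this is the best place to remove the wrong C6 series. The demand is a desilylation mild enough for the peroxide and for C4.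

**19 ⇒ 9 + 16 (via 17 and 18).** C5–C6 and C3–O2 are cut. These two bonds divide the ring into its peroxide half and its homoenolate half, each already at its ring oxidation level. The gain is a convergent union that makes the ring and two bonds in one step, with C8 prepared in 9 and C4 in 16. The demands are attack by C5 and not by C4, ring closure on C3, and tolerance of the peroxide; C6 cannot be controlled.

**9 ⇒ 8 ⇒ 6 (via 7).** O2–Si and then the C6–O bonds are cut, so the peroxy ketal becomes a plain chiral methyl ketone. The demand is a single exchange of methoxy for hydroperoxy and a silylation that does not ionise the ketal.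

**6 ⇒ 3 + 4 (via 5).** The C11–C12 bond is cut as an alkene. The trisubstituted alkene of 3 ends exactly three carbons beyond C8, and 4 supplies the remaining five methylenes and the phenyl ring. All of this precedes the peroxide, so hydrogenation is still allowed. The demand is metathesis without double-bond migration.

**3 ⇒ 2 ⇒ 1.** The C6–CH3 bond is cut. 1 brings C8 from the chiral pool with the correct configuration, β to the carbonyl and therefore not epimerisable.

**16 ⇒ 14 ⇒ 13 (via 15).** O–Si and O–acyl bonds are cut. 13 is racemic, so it is resolved as covalent diastereomers; ester cleavage and silylation share one flask. The demands are separable diastereomers and a cleavage that does not open the three-membered ring.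

**13 ⇒ 11 + 12; 11 ⇒ 10.** The C3–C4 and C3–C5 bonds of the three-membered ring are cut (Kulinkovich cyclopropanation), then the C1–O silyl bond. The Grignard partner 12 supplies C4, C5 and the C4 methyl; the ester supplies C1–C3. The demand is that the β-silyloxy ester does not eliminate.

## Other disconnections considered

Alternative 1: The cut is C6–O1, made on the (E)-C6=C7 alkene of the open-chain hydroperoxy methyl ketal A1; C7 is returned to a methylene afterwards.
- Forward step: Hg(OAc)2 would activate the alkene, and the terminal peroxide oxygen would add to the more substituted C6, anti to mercury, through a 6-exo chair, giving the organomercurial A2. Reductive demercuration and hydrolysis of the ketal and ester groups of A2 would follow.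
- In favour: cycloperoxymercuration is an established closure for 1,2-dioxanes. The closure is intramolecular, so a chair with the C4 methyl equatorial can relay the C4 configuration to C6. C1 is already at the acid level.
- Against: A1 needs a geometrically pure trisubstituted alkene between the C4 and C8 stereocentres plus a hydroperoxy ketal of a β-keto ester, which means a long linear sequence. At C6 the chair must distinguish a methyl group from the mercury-bearing C7 arm, so the relay may be weak. Hydride demercuration passes through a C7 radical β to the peroxide, which can attack the O–O bond and form an epoxide. A stoichiometric mercury salt is required, and the methyl ester must be hydrolysed with base beside the peroxide.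
- Comparison: it forms one ring bond where the chosen plan forms two, by a stereospecific anti addition instead of a stepwise cationic annulation. It is better than the chosen plan in precedent, in the chance of controlling C6 and in the oxidation level of C1. It is poorer in convergence and in step count.

Alternative 2: Three bonds are cut at once (C4–C5, C6–O1, C3–O2), leading back to the keto ester A3, the 1,1-disubstituted alkene A4 and O2.
- Forward step: Mn(OAc)3 (trivalent manganese) would oxidise the enol of A3 to a C4 radical that adds to the CH2 end of A4. The tertiary C6 radical takes up O2 and the hydroperoxide closes on the C3 ketone, giving the dioxanol A5.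
- In favour: this aerobic annulation is known for 1,3-dicarbonyl compounds and 1,1-disubstituted alkenes. It makes the ring and three bonds in one step from fragments that are one or two steps from simple materials (A4 is one Wittig step from 6).
- Against: C4 is created as a quaternary centre bearing the temporary ester. Removing it needs ester cleavage and decarboxylation through the open β-keto acid, after which C4 is reprotonated without control; the centre that the chosen plan fixes in 16 is lost and up to four diastereomers would have to be separated. The allyl group must then be cleaved oxidatively beside the peroxide, and the allyl ketone of A3 can move into conjugation or act as a second radical acceptor.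
- Comparison: it is better than the chosen plan in bonds formed per step and in precedent. It is equal at C6, which again arises from a planar intermediate without facial control. Step economy is about equal overall, because the short way to A5 is offset by several corrective steps. On stereocontrol it is clearly the poorer plan.

Alternative 3: The cuts are C6–O1 and C3–O2; taking out O2 and joining C3 to C6 gives the cyclobutanol A6.
- Forward step: Co(acac)2 and O2 would turn A6 into its alkoxyl radical. β-Scission of C3–C6 releases the ring strain and gives the C3 ketone and the tertiary C6 radical, which takes up O2 and closes on the ketone to give A7. Acid then removes the tert-butyl group.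
- In favour: the reaction type is known on cyclobutanols and is neutral and mild. All ring atoms and C1 arrive at their final oxidation levels, C4 is set beforehand, and one step remains after the key step.
- Against: A6 has three contiguous substituted ring carbons with the quaternary C6 next to the carbinol carbon. The obvious [2+2] of a ketene with A4 would place the quaternary carbon β, not α, to the carbonyl, so a longer linear construction with C4 secured separately would be needed. The scission must prefer C3–C6 over C3–C4, which rests only on tertiary versus secondary radical stability.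
- Comparison: both plans use ring strain to deliver the C3 ketone level, but here the strain sits in one advanced precursor, whereas the chosen plan stores it in a small fragment made in four steps. It is better than the chosen plan in precedent, in the oxidation level of C1 and in the length of the endgame. It is equal at C6. Its total step count is expected to be higher.

Key step: step 10

Assumptions (remarks on the chemistry):
- Commercial 1 is taken as enantiomerically pure; its optical purity should be checked because it fixes C8.
- 2, 8 and 9 are epimer mixtures at the carbon that becomes the planar C6 cation, and 5 is an E/Z mixture; neither matters.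
- Step 10 is expected to give 19 together with its (6R) epimer. This by-product series carries no number, is taken through step 11 as the (6R) epimer of 19 and of 20, and is removed there.
- C1 is carried at the alcohol level through the annulation and oxidised last. The C3 descriptor is R in 19 and S in 20–22 only because silicon changes the CIP order; the geometry is the same.
- Ethereal H2O2 and the peroxides 8 and 9 are handled cold, behind a shield and never concentrated to dryness with acid present.

## Route

Step 1
Reactants: 1 (R)-citronellal [(3R)-3,7-dimethyloct-6-enal]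
Product: 2 (4R)-4,8-dimethylnon-7-en-2-ol (both C2 epimers)
Conditions: MeMgBr (1.2 equiv), Et2O, −78 to 0 °C; aq NH4Cl
Reagents that add atoms: methylmagnesium bromide, C[Mg]Br
Why: Grignard 1,2-addition to the aldehyde supplies the future C6 methyl; the new carbinol centre is uncontrolled and is erased in step 2, and the chain stereocentre is β to the carbonyl and cannot epimerise.

Step 2
Reactants: 2 (4R)-4,8-dimethylnon-7-en-2-ol
Product: 3 (4R)-4,8-dimethylnon-7-en-2-one
Conditions: Dess–Martin periodinane (1.2 equiv), CH2Cl2, 0 °C to rt; aq Na2S2O3/NaHCO3
Reagents that add atoms: none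
Why: Dess–Martin oxidation of a secondary alcohol; the trisubstituted alkene is inert to the reagent and the stereocentre stays β to the new ketone.

Step 3
Reactants: 3 (4R)-4,8-dimethylnon-7-en-2-one; 4 hex-5-en-1-ylbenzene
Product: 6 (4R)-4-methyl-12-phenyldodecan-2-one, via (4R)-4-methyl-12-phenyldodec-7-en-2-one 5 (not isolated)
Conditions: 4 (3 equiv), second-generation Grubbs catalyst (5 mol %), 1,4-benzoquinone (10 mol %), CH2Cl2, 40 °C, N2 sweep; then EtOAc, 10% Pd/C, H2 (1 atm), rt
Reagents that add atoms: none
Why: Olefin cross-metathesis between the prenyl-type alkene of 3 and the terminal alkene of 4 is driven by loss of volatile isobutene, with benzoquinone added to suppress double-bond migration; hydrogenation over Pd/C at 1 atm then saturates the E/Z mixture without touching the ketone or the arene. The hydrogenated homodimer of 4 is a hydrocarbon and is removed by chromatography.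

Step 4
Reactants: 6 (4R)-4-methyl-12-phenyldodecan-2-one
Product: 8 (4R)-2-hydroperoxy-2-methoxy-4-methyl-12-phenyldodecane (both C2 epimers), via (4R)-2,2-dimethoxy-4-methyl-12-phenyldodecane 7 (not isolated)
Conditions: HC(OMe)3 (3 equiv), MeOH, TsOH·H2O (2 mol %), rt; volatiles removed in vacuo; then H2O2 (ca. 2 M in Et2O, 5 equiv), 0 °C; aq NaHCO3
Reagents that add atoms: trimethyl orthoformate, COC(OC)OC; methanol, CO; hydrogen peroxide, OO
Why: Acid-catalysed ketalisation followed by acid-catalysed perhydrolysis, the established way to 2-hydroperoxy-2-methoxyalkanes; the methoxycarbenium ion from 7 is captured by the more nucleophilic H2O2, and its excess together with removal of methanol favours the single exchange. The C2 configuration is irrelevant because this carbon is ionised in step 10.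

Step 5
Reactants: 8 (4R)-2-hydroperoxy-2-methoxy-4-methyl-12-phenyldodecane
Product: 9 (4R)-2-methoxy-4-methyl-12-phenyl-2-[(triethylsilyl)peroxy]dodecane (both C2 epimers)
Conditions: Et3SiCl (1.3 equiv), imidazole (2.5 equiv), DMF, 0 °C
Reagents that add atoms: chlorotriethylsilane, CC[Si](Cl)(CC)CC
Why: O-silylation of the hydroperoxide under basic conditions, a standard transformation of hydroperoxy ketals; the base prevents acid-induced ionisation of the ketal.

Step 6
Reactants: 10 methyl 3-hydroxypropanoate
Product: 11 methyl 3-[(tert-butyldimethylsilyl)oxy]propanoate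
Conditions: TBSCl (1.1 equiv), imidazole (2 equiv), DMF, 0 °C to rt
Reagents that add atoms: tert-butylchlorodimethylsilane, CC(C)(C)[Si](C)(C)Cl
Why: Routine silylation of the primary alcohol, which protects the future C1 oxygen through the organometallic and Lewis-acid steps.

Step 7
Reactants: 11 methyl 3-[(tert-butyldimethylsilyl)oxy]propanoate; 12 propylmagnesium bromide
Product: 13 rac-(1S,2R)-1-{2-[(tert-butyldimethylsilyl)oxy]ethyl}-2-methylcyclopropan-1-ol (racemate; methyl cis to the side chain, trans to OH)
Conditions: Ti(OiPr)4 (0.2 equiv), 12 (2.5 equiv, slow addition), THF/Et2O, 0 °C to rt; aq NH4Cl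
Reagents that add atoms: none
Why: Kulinkovich cyclopropanation, in which the titanium alkoxide turns 12 into a 1,2-dicarbanion equivalent of propene that adds twice to the ester carbonyl; the known preference for cis-1,2-dialkylcyclopropanols places the methyl cis to the side chain. The product is racemic, and only the C2 centre (C4 of the target) matters later.

Step 8
Reactants: 13 rac-(1S,2R)-1-{2-[(tert-butyldimethylsilyl)oxy]ethyl}-2-methylcyclopropan-1-ol
Product: 14 (1S,2R)-1-{2-[(tert-butyldimethylsilyl)oxy]ethyl}-2-methylcyclopropyl (1S,4R)-4,7,7-trimethyl-3-oxo-2-oxabicyclo[2.2.1]heptane-1-carboxylate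
Conditions: (1S)-camphanic chloride (1.2 equiv), Et3N (2 equiv), DMAP (0.1 equiv), CH2Cl2, 0 °C to rt; diastereomers separated on silica gel or by crystallisation
Reagents that add atoms: (1S)-camphanic chloride, ClC(=O)[C@@]12CC[C@@](C)(C(=O)O1)C2(C)C
Why: Cyclopropanols acylate readily for tertiary alcohols, so esterification with an enantiopure acid chloride gives two diastereomeric esters for a classical resolution. No stereocentre is formed; the wanted (1S,2R) ester is to be identified by X-ray crystallography of a crystalline diastereomer.

Step 9
Reactants: 14 (1S,2R)-1-{2-[(tert-butyldimethylsilyl)oxy]ethyl}-2-methylcyclopropyl (1S,4R)-camphanate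
Product: 16 (1S,2R)-1-{2-[(tert-butyldimethylsilyl)oxy]ethyl}-2-methyl-1-[(trimethylsilyl)oxy]cyclopropane, via lithium cyclopropanolate 15 (not isolated)
Conditions: MeLi (2.2 equiv), THF, −78 °C; then Me3SiCl (1.3 equiv), −78 to 0 °C; pentane, aq NaHCO3
Reagents that add atoms: chlorotrimethylsilane, C[Si](C)(C)Cl
Why: Ester cleavage by double addition of MeLi to the exocyclic carbonyl, which is activated by its α-oxygen and by the cyclopropanolate leaving group and should react ahead of the shielded lactone carbonyl; this releases the lithium cyclopropanolate at low temperature without the ring opening that protic base would cause. The less hindered alkoxide is silylated in the same flask, and no stereocentre is touched.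

Step 10
Reactants: 9 (4R)-2-methoxy-4-methyl-12-phenyl-2-[(triethylsilyl)peroxy]dodecane; 16 (1S,2R)-1-{2-[(tert-butyldimethylsilyl)oxy]ethyl}-2-methyl-1-[(trimethylsilyl)oxy]cyclopropane
Product: 19 (3R,4R,6S)-3-{2-[(tert-butyldimethylsilyl)oxy]ethyl}-4,6-dimethyl-6-[(2R)-2-methyl-10-phenyldecyl]-3-[(trimethylsilyl)oxy]-1,2-dioxane, via silylperoxycarbenium ion 17 (not isolated), via ring-opened oxocarbenium ion 18 (not isolated)
Conditions: 16 (1.5 equiv), TMSOTf (0.3 equiv), 2,6-di-tert-butyl-4-methylpyridine (0.5 equiv), CH2Cl2, −78 to −40 °C; Et3N, then aq NaHCO3
Reagents that add atoms: none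
Why: Proposed new method: TMSOTf removes methoxide from 9 to give the silylperoxycarbenium ion 17; the strained C3–C5 bond of 16, made electron-rich by the silyloxy group on C3, attacks C6 through its unsubstituted CH2 corner (C5), which forms C5–C6 and leaves the O-silylated oxocarbenium ion 18. The silylated peroxide oxygen O2 then adds to C3 and passes its triethylsilyl group to triflate, so the silyl triflate is regenerated and a catalytic amount suffices. The closest known reactions are the Lewis-acid annulation of silylperoxycarbenium ions with alkenes to 1,2-dioxolanes, their Hosomi–Sakurai-type capture by allylsilanes, and the opening of siloxycyclopropanes by electrophiles as ketone homoenolate equivalents; what is new is the use of the cyclopropane C–C bond as the three-carbon partner of the peroxycarbenium ion. The ring closes in the 6-exo-trig mode, O2 adding to the exocyclic C3=O+ bond. C4 is not touched and keeps the configuration of 16; C3 is expected to form with the silyloxy group axial (anomeric effect) and cis to the equatorial C4 methyl, and is reset under thermodynamic control in step 11; C6 is formed on a planar cation whose nearest stereocentres (C8, and C4 of the nucleophile) are remote, so little facial bias is expected and the (6R) epimer of 19 should form in a similar amount. The selectivity the step needs is regiochemical, attack by C5 and not by the methyl-bearing C4, and it is secured by the lower substitution of C5 facing a tertiary cation; the hindered pyridine removes traces of triflic acid that would protonate 16 to the ketone. If 18 loses its trimethylsilyl group before closure, the silylperoxy ketone that results (F3 of the fallback below) gives the same dioxanol after step 11, so both paths converge.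

Step 11
Reactants: 19 (3R,4R,6S)-3-{2-[(tert-butyldimethylsilyl)oxy]ethyl}-4,6-dimethyl-6-[(2R)-2-methyl-10-phenyldecyl]-3-[(trimethylsilyl)oxy]-1,2-dioxane (carried as the mixture with its (6R) epimer)
Product: 20 (3S,4R,6S)-3-(2-hydroxyethyl)-4,6-dimethyl-6-[(2R)-2-methyl-10-phenyldecyl]-1,2-dioxan-3-ol
Conditions: HF·pyridine, pyridine, THF, 0 °C to rt; chromatography on silica gel
Reagents that add atoms: none
Why: Fluoride-mediated desilylation cleaves the silyl ketal and the primary silyl ether under buffered, weakly acidic conditions that spare the O–O bond; ring–chain equilibration of the hemiketal then sets C3 thermodynamically with the hydroxyl axial and cis to the equatorial C4 methyl. The (6R) epimer that accompanies 19 is desilylated in the same way, so only two diastereomeric diols are expected, and chromatography at this stage removes the (6R) diol.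

Step 12
Reactants: 20 (3S,4R,6S)-3-(2-hydroxyethyl)-4,6-dimethyl-6-[(2R)-2-methyl-10-phenyldecyl]-1,2-dioxan-3-ol
Product: 22 2-[(3S,4R,6S)-3-hydroxy-4,6-dimethyl-6-[(2R)-2-methyl-10-phenyldecyl]-1,2-dioxan-3-yl]acetic acid (the target), via hemiketal aldehyde 21 (not isolated)
Conditions: TEMPO (0.2 equiv), PhI(OAc)2 (2.5 equiv), MeCN/pH 7 phosphate buffer 1:1, 0 °C to rt
Reagents that add atoms: water, O
Why: Oxoammonium-mediated oxidation takes the primary alcohol to the aldehyde and, through its hydrate, to the acid; the tertiary hemiketal hydroxyl cannot be oxidised and the dialkyl peroxide is inert to this oxidant pair. The near-neutral medium protects C4 and the masked β-keto acid.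

## Compound list

1 | (R)-citronellal | C[C@H](CCC=C(C)C)CC=O | starting material
2 | (4R)-4,8-dimethylnon-7-en-2-ol (both C2 epimers) | C[C@H](CCC=C(C)C)CC(C)O | intermediate
3 | (4R)-4,8-dimethylnon-7-en-2-one | C[C@H](CCC=C(C)C)CC(C)=O | intermediate
4 | hex-5-en-1-ylbenzene | C=CCCCCc1ccccc1 | starting material
5 | (4R)-4-methyl-12-phenyldodec-7-en-2-one (E/Z mixture, E drawn) | C[C@H](CC/C=C/CCCCc1ccccc1)CC(C)=O | intermediate (not isolated)
6 | (4R)-4-methyl-12-phenyldodecan-2-one | C[C@H](CCCCCCCCc1ccccc1)CC(C)=O | intermediate
7 | (4R)-2,2-dimethoxy-4-methyl-12-phenyldodecane | C[C@H](CCCCCCCCc1ccccc1)CC(C)(OC)OC | intermediate (not isolated)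
8 | (4R)-2-hydroperoxy-2-methoxy-4-methyl-12-phenyldodecane (both C2 epimers) | C[C@H](CCCCCCCCc1ccccc1)CC(C)(OC)OO | intermediate
9 | (4R)-2-methoxy-4-methyl-12-phenyl-2-[(triethylsilyl)peroxy]dodecane (both C2 epimers) | C[C@H](CCCCCCCCc1ccccc1)CC(C)(OC)OO[Si](CC)(CC)CC | intermediate
10 | methyl 3-hydroxypropanoate | OCCC(=O)OC | starting material
11 | methyl 3-[(tert-butyldimethylsilyl)oxy]propanoate | COC(=O)CCO[Si](C)(C)C(C)(C)C | intermediate
12 | propylmagnesium bromide | CCC[Mg]Br | starting material
13 | rac-(1S,2R)-1-{2-[(tert-butyldimethylsilyl)oxy]ethyl}-2-methylcyclopropan-1-ol (both enantiomers drawn) | C1[C@@H](C)[C@@]1(O)CCO[Si](C)(C)C(C)(C)C.C1[C@H](C)[C@]1(O)CCO[Si](C)(C)C(C)(C)C | intermediate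
14 | (1S,2R)-1-{2-[(tert-butyldimethylsilyl)oxy]ethyl}-2-methylcyclopropyl (1S,4R)-4,7,7-trimethyl-3-oxo-2-oxabicyclo[2.2.1]heptane-1-carboxylate | C1[C@@H](C)[C@@]1(OC(=O)[C@@]23CC[C@@](C)(C(=O)O2)C3(C)C)CCO[Si](C)(C)C(C)(C)C | intermediate
15 | lithium (1S,2R)-1-{2-[(tert-butyldimethylsilyl)oxy]ethyl}-2-methylcyclopropan-1-olate | [Li+].C1[C@@H](C)[C@@]1([O-])CCO[Si](C)(C)C(C)(C)C | intermediate (not isolated)
16 | (1S,2R)-1-{2-[(tert-butyldimethylsilyl)oxy]ethyl}-2-methyl-1-[(trimethylsilyl)oxy]cyclopropane | C1[C@@H](C)[C@@]1(O[Si](C)(C)C)CCO[Si](C)(C)C(C)(C)C | intermediate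
17 | (4R)-4-methyl-12-phenyl-2-[(triethylsilyl)peroxy]dodecan-2-ylium triflate (silylperoxycarbenium ion) | C[C@H](CCCCCCCCc1ccccc1)CC(C)=[O+]O[Si](CC)(CC)CC.[O-]S(=O)(=O)C(F)(F)F | intermediate (not isolated)
18 | ring-opened O-trimethylsilyl oxocarbenium triflate at C3, triethylsilylperoxy group on C6 (both C6 epimers) | C[C@H](CCCCCCCCc1ccccc1)CC(C)(OO[Si](CC)(CC)CC)C[C@@H](C)C(=[O+][Si](C)(C)C)CCO[Si](C)(C)C(C)(C)C.[O-]S(=O)(=O)C(F)(F)F | intermediate (not isolated)
19 | (3R,4R,6S)-3-{2-[(tert-butyldimethylsilyl)oxy]ethyl}-4,6-dimethyl-6-[(2R)-2-methyl-10-phenyldecyl]-3-[(trimethylsilyl)oxy]-1,2-dioxane | C[C@H](CCCCCCCCc1ccccc1)C[C@@]1(C)C[C@@H](C)[C@](O[Si](C)(C)C)(CCO[Si](C)(C)C(C)(C)C)OO1 | intermediate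
20 | (3S,4R,6S)-3-(2-hydroxyethyl)-4,6-dimethyl-6-[(2R)-2-methyl-10-phenyldecyl]-1,2-dioxan-3-ol | C[C@H](CCCCCCCCc1ccccc1)C[C@@]1(C)C[C@@H](C)[C@](O)(CCO)OO1 | intermediate
21 | 2-[(3S,4R,6S)-3-hydroxy-4,6-dimethyl-6-[(2R)-2-methyl-10-phenyldecyl]-1,2-dioxan-3-yl]acetaldehyde | C[C@H](CCCCCCCCc1ccccc1)C[C@@]1(C)C[C@@H](C)[C@](O)(CC=O)OO1 | intermediate (not isolated)
22 | 2-[(3S,4R,6S)-3-hydroxy-4,6-dimethyl-6-[(2R)-2-methyl-10-phenyldecyl]-1,2-dioxan-3-yl]acetic acid | C[C@H](CCCCCCCCc1ccccc1)C[C@@]1(C)C[C@@H](C)[C@](O)(CC(=O)O)OO1 | target

## Step count and risks

Total step count: 12. Longest linear sequence: 8 steps (steps 1–5, then 10–12); the cyclopropane branch adds 4 steps (6–9) before the union.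

Stereocentres: C8 comes from 1, C4 from the resolved 16, C6 is formed without control in step 10 and sorted in step 11, and C3 is set thermodynamically in step 11.

**Step 10 (key step, proposed new method).**
- What may go wrong: acid-induced opening of the siloxycyclopropane to the ketone outrunning C–C bond formation; too little nucleophilicity of the cyclopropane bond toward the hindered tertiary cation, so that the peroxycarbenium ion decays by proton loss or by alkyl migration to oxygen; competing attack through the methyl-bearing carbon; and the expected absence of facial selectivity at C6, which halves the material in the wanted series.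
- Fallback with known chemistry, from 6 and 16, returning at 20. Kinetic enolisation of 6 at the methyl group (KN(SiMe3)2, PhNTf2, THF, −78 °C) should give the enol triflate (4R)-4-methyl-12-phenyldodec-1-en-2-yl trifluoromethanesulfonate F1. Palladium-catalysed ring-opening coupling of 16 with F1 (Pd(PPh3)4, DMF, 60 °C; a known homoenolate cross-coupling of siloxycyclopropanes with triflates, opening the CH2–C(O) bond) should give the γ,δ-unsaturated ketone (4R,8R)-1-[(tert-butyldimethylsilyl)oxy]-4,8-dimethyl-6-methylidene-16-phenylhexadecan-3-one F2. Mukaiyama–Isayama silylperoxidation (Co(acac)2, Et3SiH, O2, ClCH2CH2Cl, rt) would place the triethylsilylperoxy group on the tertiary C6 and give (4R,8R)-1-[(tert-butyldimethylsilyl)oxy]-4,6,8-trimethyl-16-phenyl-6-[(triethylsilyl)peroxy]hexadecan-3-one F3 as both C6 epimers. HF·pyridine as in step 11 then removes both silyl groups, and the hydroperoxy ketone closes to 20 and its (6R) epimer, which are separated as in step 11.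

**Step 8 (resolution).**
- What may go wrong: insufficient chromatographic or crystallisation discrimination between the two diastereomeric esters, or partial ring opening during acylation.
- Fallback, from 13, returning at 16. Preparative chiral supercritical-fluid chromatography of 13 (polysaccharide phase, CO2/iPrOH, mass-directed collection) would give (1S,2R)-1-{2-[(tert-butyldimethylsilyl)oxy]ethyl}-2-methylcyclopropan-1-ol F4, with the configuration assigned by correlation with 14. Silylation (Me3SiCl, Et3N, CH2Cl2, 0 °C) gives 16. This path also bypasses step 9, so it removes any competition from the lactone carbonyl during the organolithium cleavage.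

**Step 3 (cross-metathesis and hydrogenation).**
- What may go wrong: double-bond migration before metathesis, which would give chain-shortened homologues that cannot be removed after hydrogenation, and incomplete conversion of the slow trisubstituted alkene.
- Fallback, from 3, returning at 7 (which then enters the perhydrolysis stage of step 4). Ketalisation of 3 (HC(OMe)3, MeOH, TsOH) gives (6R)-8,8-dimethoxy-2,6-dimethylnon-2-ene F5. Ozonolysis (O3, CH2Cl2/MeOH, NaHCO3, −78 °C; Me2S) gives (4R)-6,6-dimethoxy-4-methylheptanal F6. Wittig reaction with the ylide from (5-phenylpentyl)triphenylphosphonium bromide F7 (made from (5-bromopentyl)benzene and PPh3; NaN(SiMe3)2, THF, −78 °C) gives (4R,7Z)-2,2-dimethoxy-4-methyl-12-phenyldodec-7-ene F8. Hydrogenation (H2, Pd/C, EtOAc, trace Et3N) gives 7, with the chain length fixed by the reagents.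

**Step 4 (perhydrolysis).**
- What may go wrong: reversion of the ketal to the ketone by adventitious water, or over-exchange to the geminal dihydroperoxide, so that the mono-exchange product is obtained in a mixture.
- Fallback, from 6, returning at 8. Wittig methylenation of 6 (Ph3P=CH2, THF) gives (4R)-2,4-dimethyl-12-phenyldodec-1-ene F9. Ozonolysis in MeOH/CH2Cl2 at −78 °C forms the carbonyl oxide on the disubstituted carbon, methanol traps it and formaldehyde is lost, which gives 8 directly without concentrated H2O2.

**Step 12 (oxidation to the acid).**
- What may go wrong: oxidation through the open-chain hydroperoxide tautomer, epimerisation at C4 through the open β-keto aldehyde, or decarboxylation of the open β-keto acid.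
- Fallback, from 20, returning at 22. Exchange of the hemiketal hydroxyl for methoxy (MeOH, PPTS, rt) locks the ring as 2-[(3S,4R,6S)-3-methoxy-4,6-dimethyl-6-[(2R)-2-methyl-10-phenyldecyl]-1,2-dioxan-3-yl]ethan-1-ol F10. Oxidation of the primary alcohol (Dess–Martin periodinane, then NaClO2, NaH2PO4, 2-methylbut-2-ene) gives 2-[(3S,4R,6S)-3-methoxy-4,6-dimethyl-6-[(2R)-2-methyl-10-phenyldecyl]-1,2-dioxan-3-yl]acetic acid F11. Mild aqueous acid (dilute HCl, THF/H2O) hydrolyses the peroxy ketal to 22.

## Further compounds

F1 | step 10 | (4R)-4-methyl-12-phenyldodec-1-en-2-yl trifluoromethanesulfonate | C[C@H](CCCCCCCCc1ccccc1)CC(=C)OS(=O)(=O)C(F)(F)F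
F2 | step 10 | (4R,8R)-1-[(tert-butyldimethylsilyl)oxy]-4,8-dimethyl-6-methylidene-16-phenylhexadecan-3-one | C[C@H](CCCCCCCCc1ccccc1)CC(=C)C[C@@H](C)C(=O)CCO[Si](C)(C)C(C)(C)C
F3 | step 10 | (4R,8R)-1-[(tert-butyldimethylsilyl)oxy]-4,6,8-trimethyl-16-phenyl-6-[(triethylsilyl)peroxy]hexadecan-3-one (both C6 epimers) | C[C@H](CCCCCCCCc1ccccc1)CC(C)(OO[Si](CC)(CC)CC)C[C@@H](C)C(=O)CCO[Si](C)(C)C(C)(C)C
F4 | step 8 | (1S,2R)-1-{2-[(tert-butyldimethylsilyl)oxy]ethyl}-2-methylcyclopropan-1-ol | C1[C@@H](C)[C@@]1(O)CCO[Si](C)(C)C(C)(C)C
F5 | step 3 | (6R)-8,8-dimethoxy-2,6-dimethylnon-2-ene | C[C@H](CCC=C(C)C)CC(C)(OC)OC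
F6 | step 3 | (4R)-6,6-dimethoxy-4-methylheptanal | C[C@H](CCC=O)CC(C)(OC)OC
F7 | step 3 | (5-phenylpentyl)triphenylphosphonium bromide | [Br-].c1ccccc1CCCCC[P+](c1ccccc1)(c1ccccc1)c1ccccc1
F8 | step 3 | (4R,7Z)-2,2-dimethoxy-4-methyl-12-phenyldodec-7-ene | C[C@H](CC/C=C\CCCCc1ccccc1)CC(C)(OC)OC
F9 | step 4 | (4R)-2,4-dimethyl-12-phenyldodec-1-ene | C[C@H](CCCCCCCCc1ccccc1)CC(C)=C
F10 | step 12 | 2-[(3S,4R,6S)-3-methoxy-4,6-dimethyl-6-[(2R)-2-methyl-10-phenyldecyl]-1,2-dioxan-3-yl]ethan-1-ol | C[C@H](CCCCCCCCc1ccccc1)C[C@@]1(C)C[C@@H](C)[C@](OC)(CCO)OO1
F11 | step 12 | 2-[(3S,4R,6S)-3-methoxy-4,6-dimethyl-6-[(2R)-2-methyl-10-phenyldecyl]-1,2-dioxan-3-yl]acetic acid | C[C@H](CCCCCCCCc1ccccc1)C[C@@]1(C)C[C@@H](C)[C@](OC)(CC(=O)O)OO1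
A1 | alternative 1 | methyl (4R,6E,8R)-3-hydroperoxy-3-methoxy-4,6,8-trimethyl-16-phenylhexadec-6-enoate (both C3 epimers) | C[C@H](CCCCCCCCc1ccccc1)/C=C(\C)C[C@@H](C)C(OC)(OO)CC(=O)OC
A2 | alternative 1 | methyl 2-[(3S,4R,6R)-6-[(1S,2R)-1-(acetoxymercurio)-2-methyl-10-phenyldecyl]-3-methoxy-4,6-dimethyl-1,2-dioxan-3-yl]acetate | C[C@H](CCCCCCCCc1ccccc1)[C@H]([Hg]OC(C)=O)[C@@]1(C)C[C@@H](C)[C@](OC)(CC(=O)OC)OO1
A3 | alternative 2 | tert-butyl 2-methyl-3-oxohex-5-enoate (racemic) | C=CCC(=O)C(C)C(=O)OC(C)(C)C
A4 | alternative 2 | (4R)-2,4-dimethyl-12-phenyldodec-1-ene | C[C@H](CCCCCCCCc1ccccc1)CC(C)=C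
A5 | alternative 2 | tert-butyl (3S,4S,6S)-3-hydroxy-4,6-dimethyl-6-[(2R)-2-methyl-10-phenyldecyl]-3-(prop-2-en-1-yl)-1,2-dioxane-4-carboxylate | C[C@H](CCCCCCCCc1ccccc1)C[C@@]1(C)C[C@@](C(=O)OC(C)(C)C)(C)[C@](O)(CC=C)OO1
A6 | alternative 3 | tert-butyl 2-{(4R)-1-hydroxy-2,4-dimethyl-2-[(2R)-2-methyl-10-phenyldecyl]cyclobutyl}acetate (ring C1 and C2 of either configuration) | C[C@H](CCCCCCCCc1ccccc1)CC1(C)C[C@@H](C)C1(O)CC(=O)OC(C)(C)C
A7 | alternative 3 | tert-butyl 2-[(3S,4R,6S)-3-hydroxy-4,6-dimethyl-6-[(2R)-2-methyl-10-phenyldecyl]-1,2-dioxan-3-yl]acetate | C[C@H](CCCCCCCCc1ccccc1)C[C@@]1(C)C[C@@H](C)[C@](O)(CC(=O)OC(C)(C)C)OO1
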